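**Retrosynthetic overview**

1. Bicycle numbering used below: C1 (bridgehead, OMe), C2 (CHOAc), C3 (=C–OMe), C4 (=CH), C5 (bridgehead, allyl), C6 (CHMe), C7 (CH–aryl), C8 (bridging C=O). The target is traced back through phenol desilylation, acetylation and a Luche reduction (hydride syn to C8) to a bicyclo[3.2.1]oct-3-ene-2,8-dione, and from there (Saegusa–Ito) to the saturated 2,8-dione.
2. Key disconnection of that dione: the C7–aryl bond and the C1–C2 bond in one operation. A copper-catalysed 1,4-addition of an aryl Grignard reagent to a 2-methoxycyclopentenone is followed by Claisen closure of the resulting enolate onto the ester of a three-carbon arm at C5. This closes the six-membered ring C1–C2–C3–C4–C5–C8, the last ring formed.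
3. Enabling feature: the bridging ketone C8 is the carbonyl of the five-membered ring C8–C1–C7–C6–C5. Bridgehead C1 is therefore its α-carbon, C7 its β-carbon, and C2 the 1,3-carbonyl partner of C8, so adding the aryl group to C7 generates exactly the C1 enolate that forms C1–C2.
4. The 2-methoxycyclopentenone comes from a cyclopentenone (epoxidation, methoxide opening/dehydration), which comes from a keto ester by IBX dehydrogenation. The keto ester comes from Michael addition of 2-allyl-3-methylcyclopentanone to methyl 2-methoxyacrylate (quaternary C5), and the ketone from CuH asymmetric reduction/allylation of 3-methylcyclopentenone.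
5. Stereochemistry: C6 by catalysis (step 1); C5 (step 2), C7 and C1 (step 7) and C2 (step 9) by relay. Ring order: cyclopentane (purchased), then the six-membered ring (step 7).

Key step: step 7

Remark: the CH(OMe) carbon of the ester arm (later C3) is formed without control in step 2, is carried as a mixture of epimers (drawn without configuration) and becomes sp2 in step 8.
Assumption: (S)-p-Tol-BINAP is the ligand antipode that gives the (3S) series in step 1; should the sense be the opposite, the (R)-ligand is used and nothing else changes.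
Remark: 3-methylcyclopent-2-en-1-one, methyl 2-methoxyacrylate and 4-bromo-2,6-dimethoxyphenol are taken as purchased.

**Route**

Step 1
Reactants: 1 3-methylcyclopent-2-en-1-one
Product: 3 (2R,3S)-3-methyl-2-(prop-2-en-1-yl)cyclopentan-1-one, via diphenylsilyl bis-enol ether 2 (not isolated)
Conditions: CuCl (5 mol %), NaOt-Bu (5 mol %), (S)-p-Tol-BINAP (5 mol %), Ph2SiH2 (0.51 equiv), toluene, 0 °C; then allyl bromide (1.5 equiv), TBAT (1.1 equiv), CH2Cl2, 0 → 25 °C
Reagents that add atoms: allyl bromide C=CCBr
Why: Copper hydride asymmetric conjugate reduction sets the methyl-bearing carbon (later C6) under ligand control and leaves a regiodefined silyl enol ether, which fluoride-promoted allylation alkylates at C2 trans to the methyl group; the C2 configuration is not needed, since this carbon is enolised again in step 2.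

Step 2
Reactants: 3 (2R,3S)-3-methyl-2-(prop-2-en-1-yl)cyclopentan-1-one; 4 methyl 2-methoxyprop-2-enoate
Product: 5 methyl 2-methoxy-3-[(1R,2S)-2-methyl-5-oxo-1-(prop-2-en-1-yl)cyclopentyl]propanoate
Conditions: KOt-Bu (0.2 equiv), t-BuOH/THF 1:4, 4 (1.1 equiv), 0 → 25 °C
Reagents that add atoms: none
Why: Base-catalysed Michael addition under equilibrating conditions goes through the more substituted enolate, and the acrylate should add to the enolate face anti to the neighbouring methyl group, which makes the quaternary carbon (later C5) with the ester arm trans and the allyl group cis to methyl.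

Step 3
Reactants: 5 methyl 2-methoxy-3-[(1R,2S)-2-methyl-5-oxo-1-(prop-2-en-1-yl)cyclopentyl]propanoate
Product: 6 methyl 2-methoxy-3-[(1R,2S)-2-methyl-5-oxo-1-(prop-2-en-1-yl)cyclopent-3-en-1-yl]propanoate
Conditions: IBX (1.5 equiv), DMSO/fluorobenzene 1:2, 65 °C
Reagents that add atoms: none
Why: IBX dehydrogenation of a ketone to an enone; the quaternary α-carbon leaves the CH2–CH2 side as the only place for the double bond, and the ester and the terminal alkene should not react.

Step 4
Reactants: 6 methyl 2-methoxy-3-[(1R,2S)-2-methyl-5-oxo-1-(prop-2-en-1-yl)cyclopent-3-en-1-yl]propanoate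
Product: 7 the 3,4-epoxide of 6 (oxirane on the ring face opposite to the 2-methyl group)
Conditions: 30% aq. H2O2 (3 equiv), NaOH (0.2 equiv), MeOH, 0 °C
Reagents that add atoms: hydrogen peroxide OO
Why: Weitz–Scheffer nucleophilic epoxidation touches only the electron-poor enone double bond, not the allyl group, and hydroperoxide should add anti to the adjacent methyl group (this configuration is lost again in step 5).

Step 5
Reactants: 7 the 3,4-epoxide of 6
Product: 9 methyl 2-methoxy-3-[(1R,2S)-4-methoxy-2-methyl-5-oxo-1-(prop-2-en-1-yl)cyclopent-3-en-1-yl]propanoate, via hydroxy methoxy ketone 8 (not isolated)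
Conditions: NaOMe (0.5 equiv), MeOH, 0 → 25 °C
Reagents that add atoms: methanol CO
Why: Methoxide opens the α,β-epoxy ketone at the carbonyl-activated α-carbon (SN2) and the β-hydroxy ketone loses water by E1cB to give the 2-methoxy enone, the only regioisomer possible because the other α-carbon is quaternary; the low temperature is chosen to limit γ-deprotonation at the methyl-bearing carbon.

Step 6
Reactants: 10 4-bromo-2,6-dimethoxyphenol
Product: 11 (4-bromo-2,6-dimethoxyphenoxy)(tert-butyl)dimethylsilane
Conditions: TBSCl (1.2 equiv), imidazole (2.2 equiv), DMF, 25 °C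
Reagents that add atoms: tert-butyldimethylsilyl chloride CC(C)(C)[Si](C)(C)Cl
Why: Standard silylation of a phenol; the aryl silyl ether should survive the organomagnesium, enolisation, hydride and acylation steps and come off with fluoride at the end.

Step 7
Reactants: 9 methyl 2-methoxy-3-[(1R,2S)-4-methoxy-2-methyl-5-oxo-1-(prop-2-en-1-yl)cyclopent-3-en-1-yl]propanoate; 11 (4-bromo-2,6-dimethoxyphenoxy)(tert-butyl)dimethylsilane
Product: 14 (1R,5R,6S,7R)-7-{4-[(tert-butyldimethylsilyl)oxy]-3,5-dimethoxyphenyl}-1,3-dimethoxy-6-methyl-5-(prop-2-en-1-yl)bicyclo[3.2.1]octane-2,8-dione, via aryl Grignard reagent 12 (not isolated), via magnesium enolate 13 (not isolated)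
Conditions: 11 (1.3 equiv), Mg, LiCl, THF, 25 °C; CuBr·SMe2 (20 mol %), THF, −40 °C; add 9, −40 → 0 °C; pH 7 buffer, −40 °C
Reagents that add atoms: none
Why: The arylcopper species made from 12 adds 1,4 to the 2-methoxycyclopentenone (magnesium can chelate the carbonyl and methoxy oxygens, and 1,2-addition is blocked by the quaternary α′-carbon) to give the fully substituted enolate 13, whose α-carbon C1 attacks the ester carbonyl of the arm on C5 and expels methoxide; the base present then deprotonates the product at C3, which drives the closure and protects the non-enolisable C8/C1/C2 1,3-dione from retro-Claisen opening until the cold neutral quench. The closest known reaction type is copper-mediated conjugate addition with in situ Dieckmann/Claisen trapping of the enolate by a tethered ester. The six-membered ring C1–C2–C3–C4–C5–C8 closes by C1–C2 bond formation in a 6-(enolendo)-exo-trig mode, and no other ring forms. C7 is controlled by the C6 methyl group (the aryl group enters the enone face anti to it, as is general for 4-substituted cyclopentenones), and C1 is controlled by the tether, because the ester arm sits on the C5 face trans to methyl and can reach C1 only on that face, which places the bridge cis to the new aryl group and OMe on the outside. The step needs 1,4- over 1,2-addition (copper and the hindered C8), anti over syn arylation (C6 methyl) and C- over O-acylation (the enol lactone from O-acylation is reopened by methoxide, whereas the C-acyl product is withdrawn as its C3 enolate).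

Step 8
Reactants: 14 (1R,5R,6S,7R)-bicyclo[3.2.1]octane-2,8-dione from step 7
Product: 16 (1R,5S,6S,7R)-7-{4-[(tert-butyldimethylsilyl)oxy]-3,5-dimethoxyphenyl}-1,3-dimethoxy-6-methyl-5-(prop-2-en-1-yl)bicyclo[3.2.1]oct-3-ene-2,8-dione, via trimethylsilyl enol ether 15 (not isolated)
Conditions: TMSOTf (1.5 equiv), Et3N (2 equiv), CH2Cl2, 0 °C; then Pd(OAc)2 (1.1 equiv), MeCN, 25 °C
Reagents that add atoms: none
Why: Only C3–H is enolisable in 14 (both bridgeheads are quaternary), so soft enolisation gives one silyl enol ether, and Saegusa–Ito oxidation with β-hydride loss from C4 gives the 3-methoxy enone and removes the uncontrolled C3 centre.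

Step 9
Reactants: 16 (1R,5S,6S,7R)-bicyclo[3.2.1]oct-3-ene-2,8-dione from step 8
Product: 17 (1S,2R,5S,6S,7R)-7-{4-[(tert-butyldimethylsilyl)oxy]-3,5-dimethoxyphenyl}-2-hydroxy-1,3-dimethoxy-6-methyl-5-(prop-2-en-1-yl)bicyclo[3.2.1]oct-3-en-8-one
Conditions: NaBH4 (1.2 equiv), CeCl3·7H2O (1.2 equiv), MeOH, −78 °C
Reagents that add atoms: none
Why: Luche reduction should take the enone carbonyl C2 in preference to the bridging ketone C8, which lies between two quaternary carbons, and hydride should arrive on the C2 face syn to the one-carbon bridge, away from the endo aryl group on C7, which gives the (2R) alcohol with the hydroxyl on the side of the C6–C7 bridge.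

Step 10
Reactants: 17 (1S,2R,5S,6S,7R)-2-hydroxy ketone from step 9
Product: 18 (1S,2R,5S,6S,7R)-7-{4-[(tert-butyldimethylsilyl)oxy]-3,5-dimethoxyphenyl}-1,3-dimethoxy-6-methyl-8-oxo-5-(prop-2-en-1-yl)bicyclo[3.2.1]oct-3-en-2-yl acetate
Conditions: Ac2O (3 equiv), pyridine, DMAP (10 mol %), CH2Cl2, 0 → 25 °C
Reagents that add atoms: acetic anhydride CC(=O)OC(C)=O
Why: DMAP-catalysed acetylation of the secondary alcohol; no other free hydroxyl is present and the basic medium spares the enol ether.

Step 11
Reactants: 18 silyl-protected acetate from step 10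
Product: 19 (1S,2R,5S,6S,7R)-7-(4-hydroxy-3,5-dimethoxyphenyl)-1,3-dimethoxy-6-methyl-8-oxo-5-(prop-2-en-1-yl)bicyclo[3.2.1]oct-3-en-2-yl acetate
Conditions: TBAF (1.1 equiv), AcOH (1.2 equiv), THF, 0 °C
Reagents that add atoms: none
Why: Fluoride cleaves the aryl silyl ether much faster than it touches the secondary acetate, and buffering with acetic acid keeps the phenoxide from attacking the acetate or opening the β-acyloxy ketone.

**Compound list**

1 | 3-methylcyclopent-2-en-1-one | CC1=CC(=O)CC1 | starting material
2 | bis{[(3S)-3-methylcyclopent-1-en-1-yl]oxy}diphenylsilane (not isolated) | C[C@H]1CCC(O[Si](c2ccccc2)(c2ccccc2)OC2=C[C@@H](C)CC2)=C1 | intermediate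
3 | (2R,3S)-3-methyl-2-(prop-2-en-1-yl)cyclopentan-1-one | O=C1CC[C@H](C)[C@H]1CC=C | intermediate
4 | methyl 2-methoxyprop-2-enoate | C=C(OC)C(=O)OC | starting material
5 | methyl 2-methoxy-3-[(1R,2S)-2-methyl-5-oxo-1-(prop-2-en-1-yl)cyclopentyl]propanoate (epimers at the CH(OMe) carbon) | O=C1CC[C@H](C)[C@@]1(CC=C)CC(OC)C(=O)OC | intermediate
6 | methyl 2-methoxy-3-[(1R,2S)-2-methyl-5-oxo-1-(prop-2-en-1-yl)cyclopent-3-en-1-yl]propanoate | O=C1C=C[C@H](C)[C@@]1(CC=C)CC(OC)C(=O)OC | intermediate
7 | 3,4-epoxide of 6, oxirane trans to the ring methyl group | O=C1[C@H]2O[C@H]2[C@H](C)[C@@]1(CC=C)CC(OC)C(=O)OC | intermediate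
8 | 3-hydroxy-4-methoxy ketone from opening of 7 (ring OMe trans to OH; not isolated) | O=C1[C@H](OC)[C@@H](O)[C@H](C)[C@@]1(CC=C)CC(OC)C(=O)OC | intermediate
9 | methyl 2-methoxy-3-[(1R,2S)-4-methoxy-2-methyl-5-oxo-1-(prop-2-en-1-yl)cyclopent-3-en-1-yl]propanoate | O=C1C(OC)=C[C@H](C)[C@@]1(CC=C)CC(OC)C(=O)OC | intermediate
10 | 4-bromo-2,6-dimethoxyphenol | COc1cc(Br)cc(OC)c1O | starting material
11 | (4-bromo-2,6-dimethoxyphenoxy)(tert-butyl)dimethylsilane | COc1cc(Br)cc(OC)c1O[Si](C)(C)C(C)(C)C | intermediate
12 | {4-[(tert-butyldimethylsilyl)oxy]-3,5-dimethoxyphenyl}magnesium bromide (not isolated) | COc1cc([Mg]Br)cc(OC)c1O[Si](C)(C)C(C)(C)C | intermediate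
13 | bromomagnesium enolate of the 1,4-adduct: aryl trans to methyl, ester arm cis to aryl (not isolated) | Br[Mg]OC1=C(OC)[C@@H](c2cc(OC)c(O[Si](C)(C)C(C)(C)C)c(OC)c2)[C@H](C)[C@@]1(CC=C)CC(OC)C(=O)OC | intermediate
14 | (1R,5R,6S,7R)-7-{4-[(tert-butyldimethylsilyl)oxy]-3,5-dimethoxyphenyl}-1,3-dimethoxy-6-methyl-5-(prop-2-en-1-yl)bicyclo[3.2.1]octane-2,8-dione (C3 epimers) | C=CC[C@]12CC(OC)C(=O)[C@](OC)(C1=O)[C@@H](c1cc(OC)c(O[Si](C)(C)C(C)(C)C)c(OC)c1)[C@@H]2C | intermediate
15 | 2-trimethylsilyl enol ether of 14, C2=C3 (not isolated) | C=CC[C@]12CC(OC)=C(O[Si](C)(C)C)[C@](OC)(C1=O)[C@@H](c1cc(OC)c(O[Si](C)(C)C(C)(C)C)c(OC)c1)[C@@H]2C | intermediate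
16 | (1R,5S,6S,7R)-7-{4-[(tert-butyldimethylsilyl)oxy]-3,5-dimethoxyphenyl}-1,3-dimethoxy-6-methyl-5-(prop-2-en-1-yl)bicyclo[3.2.1]oct-3-ene-2,8-dione | C=CC[C@]12C=C(OC)C(=O)[C@](OC)(C1=O)[C@@H](c1cc(OC)c(O[Si](C)(C)C(C)(C)C)c(OC)c1)[C@@H]2C | intermediate
17 | (1S,2R,5S,6S,7R)-7-{4-[(tert-butyldimethylsilyl)oxy]-3,5-dimethoxyphenyl}-2-hydroxy-1,3-dimethoxy-6-methyl-5-(prop-2-en-1-yl)bicyclo[3.2.1]oct-3-en-8-one | C=CC[C@]12C=C(OC)[C@@H](O)[C@](OC)(C1=O)[C@@H](c1cc(OC)c(O[Si](C)(C)C(C)(C)C)c(OC)c1)[C@@H]2C | intermediate
18 | (1S,2R,5S,6S,7R)-7-{4-[(tert-butyldimethylsilyl)oxy]-3,5-dimethoxyphenyl}-1,3-dimethoxy-6-methyl-8-oxo-5-(prop-2-en-1-yl)bicyclo[3.2.1]oct-3-en-2-yl acetate | C=CC[C@]12C=C(OC)[C@@H](OC(C)=O)[C@](OC)(C1=O)[C@@H](c1cc(OC)c(O[Si](C)(C)C(C)(C)C)c(OC)c1)[C@@H]2C | intermediate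
19 | (1S,2R,5S,6S,7R)-7-(4-hydroxy-3,5-dimethoxyphenyl)-1,3-dimethoxy-6-methyl-8-oxo-5-(prop-2-en-1-yl)bicyclo[3.2.1]oct-3-en-2-yl acetate | C=CC[C@]12C=C(OC)[C@@H](OC(C)=O)[C@](OC)(C1=O)[C@@H](c1cc(OC)c(O)c(OC)c1)[C@@H]2C | target

**Step count and risks**

Total steps: 11. Longest linear sequence: 10 (steps 1–5 and 7–11; step 6 is a one-step side branch).

Steps most likely to fail:

Step 7. The conjugate addition to the electron-rich, hindered α-methoxy enone may be slow. The enolate may acylate on oxygen to give an enol lactone. Methoxide may reopen the bridged 1,3-dione by retro-Claisen cleavage, or excess Grignard reagent may add to the product ketones. The fallback separates the events and sets out from 6. A TMSCl-accelerated aryl cuprate addition (from 12, CuBr·SMe2, TMSCl, THF, −78 °C) to the plain enone should give the trimethylsilyl enol ether of the 1,4-adduct F1, with the aryl group trans to methyl. Rubottom oxidation (m-CPBA, NaHCO3, CH2Cl2, then mild acid) should give the α-hydroxy ketone F2. Methylation (Me3OBF4, proton sponge, CH2Cl2) should give the α-methoxy ketone F3, whose only enolisable ketone position is the future C1. LiHMDS (2.2 equiv, THF, −78 → 0 °C) then closes the ring by Dieckmann condensation, and the route is rejoined at 14.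

Step 2. Michael addition may occur at the less substituted α-carbon, and the captodative acrylate may react slowly enough for double addition or retro-Michael equilibration to compete. The fallback fixes the regiochemistry through an enone and sets out from 3. Kinetic deprotonation (LDA, THF, −78 °C) followed by N-tert-butylbenzenesulfinimidoyl chloride should give (4S,5R)-4-methyl-5-(prop-2-en-1-yl)cyclopent-2-en-1-one F4. Its α′-lithium enolate (LDA, −78 °C), the only enolate available next to the carbonyl, is added to 4 and quenched at −78 °C before the ester enolate can add back to the enone. This gives 6 directly, so the route is rejoined at 6.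

Step 5. Methoxide may remove the γ-proton of the enone and erode the configuration at the methyl-bearing carbon, may open the epoxide at the β-carbon, or may trigger benzilic-type contraction of the dione formed. The fallback avoids base and sets out from 7. Acid-mediated isomerisation (H2SO4, AcOH, 25 °C) should give the diosphenol, methyl 3-[(1R,2S)-4-hydroxy-2-methyl-5-oxo-1-(prop-2-en-1-yl)cyclopent-3-en-1-yl]-2-methoxypropanoate F5. This is O-methylated under neutral conditions (TMSCHN2, MeOH/toluene, 25 °C), and the route is rejoined at 9.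

**Further compounds**

F1 | step 7 | trimethylsilyl enol ether of the 1,4-aryl adduct of 6 (aryl trans to methyl) | C[Si](C)(C)OC1=C[C@@H](c2cc(OC)c(O[Si](C)(C)C(C)(C)C)c(OC)c2)[C@H](C)[C@@]1(CC=C)CC(OC)C(=O)OC
F2 | step 7 | α-hydroxy ketone from Rubottom oxidation of F1 (OH trans to aryl) | O=C1[C@H](O)[C@@H](c2cc(OC)c(O[Si](C)(C)C(C)(C)C)c(OC)c2)[C@H](C)[C@@]1(CC=C)CC(OC)C(=O)OC
F3 | step 7 | α-methoxy ketone from methylation of F2 | O=C1[C@H](OC)[C@@H](c2cc(OC)c(O[Si](C)(C)C(C)(C)C)c(OC)c2)[C@H](C)[C@@]1(CC=C)CC(OC)C(=O)OC
F4 | step 2 | (4S,5R)-4-methyl-5-(prop-2-en-1-yl)cyclopent-2-en-1-one | O=C1C=C[C@H](C)[C@H]1CC=C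
F5 | step 5 | methyl 3-[(1R,2S)-4-hydroxy-2-methyl-5-oxo-1-(prop-2-en-1-yl)cyclopent-3-en-1-yl]-2-methoxypropanoate | O=C1C(O)=C[C@H](C)[C@@]1(CC=C)CC(OC)C(=O)OC
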